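The second of waiting is the unit of this account: for each mole of substrate turned into product the catalyst waits at each stop of its round, and those waits add up like entries in a ledger.

substrate 1.7 M; coupling partner 2.04 M; free catalyst 17 mM

    substrate + free catalyst ⇌ catalyst intermediate A (K1 = 0.269 M⁻¹, k1 = 0.405 M⁻¹ s⁻¹)
    catalyst intermediate A → catalyst intermediate B (k2 = 0.406 s⁻¹)
    coupling partner + catalyst intermediate B ⇌ catalyst intermediate C (K3 = 1.07 M⁻¹, k3 = 7.69 M⁻¹ s⁻¹)
    catalyst intermediate C → released group + catalyst intermediate D (k4 = 52.8 s⁻¹)
    catalyst intermediate D → free catalyst + product (k5 = 76.5 s⁻¹)
    free catalyst → spent catalyst (k6 = 0.00579 s⁻¹)

- apparent order in coupling partner when 20% of the substrate are converted (percent change of the rate of making product for one percent more coupling partner charged)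

Substrate is the limiting reagent by charge. This reckoning replaces the curve by one point, 20% conversion, where substrate stands at 1.36 M and coupling partner at 1.70 M. The first entry is the free wait τ_F, the time free catalyst spends per completed turnover, 8.55 s; it counts every binding that falls back from intermediate A. Intermediate A then waits 2.46 s. Intermediate B waits 0.0869 s, with the returns from intermediate C included, and intermediates C and D together take 0.0320 s. The books close at 11.1 s per turnover.

The rate goes as live catalyst over this sum, and coupling partner stands in the entry of intermediate B, which is a share 0.00781 of the sum. The expression for the free wait holds no partner, so this reckoning takes the live catalyst at a given conversion as the same with more partner charged. One percent more partner charged raises its concentration at that point by 1.20 percent, so this reckoning gives an order of 0.00937.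

The forecast says 0.01, on the grounds that “extra partner frees almost no catalyst”. It names the step from intermediate A as limiting, whereas this ledger's largest entry is the free wait.

The simulation gives 0.0090. With substrate at its mean on the way to 20%, τ_F in this flask becomes 7.60 s, so free catalyst turns over 22.7 times per loss to spent catalyst, which allows product of 22.7% of the substrate charged; the flask reads 22.3% at 100 min. By this reckoning 15.0 mM of catalyst goes to spent catalyst on the way to 20%, which keeps 2.04 mM live, while twice the charge keeps 19.0 mM, a reckoned factor of 9.33 on the rate, and the run with twice the free catalyst gives 9.65.

The constants used here come from no measurement; the flask was simulated.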